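**Retrosynthetic overview**
- The C8–O acyl bond is cut last: site-selective esterification of a 6,8-diol allyl ester with the protected (R)-side-chain acid; C15–OH comes from a late allylic hydroxylation and the acid from a final deallylation/desilylation.
- The diol ester comes from an all-cis bis-γ-lactone (double ring opening, decarboxylative methylenation). Key C8–O bond: a malonate carboxylate displaces a C8 bromide with inversion right after the C6–O-tethered radical closure of C7–C11 (new tandem).
- The C6–O bond comes from nucleophilic epoxidation of a cyclohexenone, then Wharton transposition to the allylic alcohol.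
- The carbocycle comes from (−)-verbenone: vinyl cuprate addition sets C10, and acid-mediated cyclobutane cleavage releases the C5 isopropenyl group.
- Ring order: the six-membered carbocycle first (by opening the bicycle); then the tether lactone at O6 and the second lactone at O8 in one step; both lactones are opened again.

Locants: C10 is the ring carbon with methyl and vinyl (C1=C2), C9 the ring CH2, then C8, C7, C6, C5 round the ring; C4(=C3)–C15 is the propenyl group on C5 and C11(=C13)–C12 the three-carbon unit on C7. Descriptors quoted with these locants refer to them.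

Assumption: (−)-verbenone of at least 97% ee (from high-ee (−)-α-pinene) is used.

**Step 1**
Reactants: 1 (1S,5S)-(−)-verbenone; 2 vinylmagnesium bromide
Product: 4 (1S,4R,5R)-4,6,6-trimethyl-4-vinylbicyclo[3.1.1]heptan-2-one, via bromomagnesium enolate 3 (not isolated)
Conditions: CuBr·SMe2 (10 mol %), THF, −40 → 0 °C; then 1 M HCl
Reagents that add atoms: none
Why: Copper-catalysed conjugate addition of the Grignard reagent, in which vinyl enters C4 anti to the gem-dimethyl bridge and so fixes the quaternary centre (later C10) with vinyl trans to the future isopropenyl group.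

**Step 2**
Reactants: 4
Product: 6 (3R,4R)-3-methyl-4-(prop-1-en-2-yl)-3-vinylcyclohexan-1-one, via enol acetate 5 (not isolated)
Conditions: BF3·OEt2, Zn(OAc)2 (cat.), Ac2O, CH2Cl2, 0 → 25 °C; then K2CO3 (cat.), MeOH
Reagents that add atoms: none
Why: Lewis-acid cyclobutane fragmentation of a nopinone-type ketone (only the bond between the α-bridgehead and the CMe2 carbon can break), giving the enol acetate and a tertiary cation that loses a methyl proton to the isopropenyl group; C5 and C10 are untouched and methanolysis frees the ketone.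

**Step 3**
Reactants: 6
Product: 7 (4R,5R)-5-methyl-4-(prop-1-en-2-yl)-5-vinylcyclohex-2-en-1-one
Conditions: IBX, DMSO, 70 °C
Reagents that add atoms: none
Why: IBX dehydrogenation of the ketone to the enone, which can only occur towards C7–C6 because C10 is quaternary.

**Step 4**
Reactants: 7
Product: 8 (1S,4R,5R,6S)-4-methyl-5-(prop-1-en-2-yl)-4-vinyl-7-oxabicyclo[4.1.0]heptan-2-one
Conditions: 30% H2O2, NaOH (cat.), MeOH, 0 °C
Reagents that add atoms: hydrogen peroxide (OO)
Why: Weitz–Scheffer nucleophilic epoxidation, in which hydroperoxide attacks C6 anti to the neighbouring C5 isopropenyl group and the axial C10 methyl, so the new C6–O bond is trans to the C5 substituent (sets C6).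

**Step 5**
Reactants: 8
Product: 9 (1R,5R,6R)-5-methyl-6-(prop-1-en-2-yl)-5-vinylcyclohex-2-en-1-ol
Conditions: N2H4·H2O, AcOH (cat.), MeOH, 0 → 25 °C
Reagents that add atoms: none
Why: Wharton transposition (epoxy hydrazone fragmentation with loss of N2), which removes the C8 carbonyl, places the alkene at C7=C8 and leaves the C6–O bond and its configuration untouched.

**Step 6**
Reactants: 9; 10 Meldrum's acid
Product: 11 3-oxo-3-{[(1R,5R,6R)-5-methyl-6-(prop-1-en-2-yl)-5-vinylcyclohex-2-en-1-yl]oxy}propanoic acid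
Conditions: toluene, 100 °C
Reagents that add atoms: none
Why: Thermal acylation of the alcohol by ring opening of Meldrum's acid with loss of acetone, which installs the hydrogen malonate tether on O6 without touching a stereocentre.

**Step 7**
Reactants: 11
Product: 14 bis-γ-lactone (5R,6S,7R,8R,10R,11S) in which the malonyl carbon C11 on C7 is closed onto O6 and O8, via bromomalonate 12 (not isolated), via bromo lactone acid 13 (not isolated)
Conditions: CBrCl3 (1.1 equiv), DBU (2.2 equiv), MeCN, 0 °C; fac-Ir(ppy)3 (1 mol %), 450 nm LED, 25 °C; then 45 °C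
Reagents that add atoms: none
Why: Proposed new method: a one-pot bromination, visible-light bromine-atom-transfer radical cyclisation and carboxylate displacement (carbolactonisation) of an allylic hydrogen malonate, in which the malonyl radical from 12 closes 5-exo onto C7 on the face held by the C6–O tether (cis-fused first lactone, sets C7), the C8 radical takes bromine from 12 on the open opposite face, and the carboxylate on C11 then displaces that bromide from the tether face with inversion so that the new C8–O bond is cis to C7–C11 and C6–O (sets C8, C9 stays CH2); the closest known reaction types are photoredox atom-transfer radical cyclisation of bromomalonates and the Mn(OAc)3/Cu(OAc)2 oxidative lactonisation of allyl malonates, which here would risk β-hydride loss to a C8=C9 alkene.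

**Step 8**
Reactants: 14; 15 formaldehyde
Product: 18 allyl 2-[(1R,2S,3R,4R,6R)-2,6-dihydroxy-4-methyl-3-(prop-1-en-2-yl)-4-vinylcyclohexyl]acrylate, via dilithium malonate 16 (not isolated), via lithium acrylate 17 (not isolated)
Conditions: LiOH (2.1 equiv), THF–H2O, 25 °C; aq. CH2O, Et2NH (cat.), AcOH (1 equiv), 50 °C; evaporate; allyl bromide, DMF, 25 °C
Reagents that add atoms: lithium hydroxide ([Li+].[OH-]); allyl bromide (C=CCBr)
Why: Saponification of both lactones, Mannich-type decarboxylative methylenation of the resulting malonate and O-alkylation of the carboxylate, all run without acidification so that the cis γ-hydroxy acid never relactonises; no stereocentre is touched.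

**Step 9**
Reactants: 19 (tert-butyldimethylsilyloxy)acetaldehyde; 20 1,1,1,3,3,3-hexafluoropropan-2-yl acrylate
Product: 21 1,1,1,3,3,3-hexafluoropropan-2-yl (3R)-4-[(tert-butyldimethylsilyl)oxy]-3-hydroxy-2-methylidenebutanoate
Conditions: α-isocupreine (10 mol %), DMF, −55 °C
Reagents that add atoms: none
Why: Cinchona-catalysed asymmetric Morita–Baylis–Hillman reaction, in which the quinine-derived catalyst (pseudoenantiomer of β-isocupreidine) is expected to give the (R)-carbinol for this α-silyloxy aldehyde.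

**Step 10**
Reactants: 21
Product: 22 1,1,1,3,3,3-hexafluoropropan-2-yl (3R)-3,4-bis[(tert-butyldimethylsilyl)oxy]-2-methylidenebutanoate
Conditions: TBSOTf, 2,6-lutidine, CH2Cl2, −78 → 0 °C
Reagents that add atoms: tert-butyldimethylsilyl triflate (CC(C)(C)[Si](C)(C)OS(=O)(=O)C(F)(F)F)
Why: Silyl protection of the secondary alcohol under non-nucleophilic base, which leaves the activated ester and the stereocentre intact.

**Step 11**
Reactants: 22
Product: 23 (3R)-3,4-bis[(tert-butyldimethylsilyl)oxy]-2-methylidenebutanoic acid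
Conditions: LiOH, THF–H2O, 0 °C; then 1 M HCl to pH 3
Reagents that add atoms: lithium hydroxide ([Li+].[OH-])
Why: Saponification of the activated hexafluoroisopropyl ester, which is fast at 0 °C and does not disturb the silyl ethers or the carbinol centre.

**Step 12**
Reactants: 18; 23
Product: 25 O8 ester (5R,6S,7S,8R,10R,3'R) of diol 18 acylated at O8 by acid 23, via mixed anhydride 24 (not isolated)
Conditions: 2,4,6-Cl3C6H2COCl, Et3N, THF, 0 °C; then 18, DMAP, toluene, 25 °C
Reagents that add atoms: none
Why: Yamaguchi esterification, site-selective because the equatorial C8 hydroxyl has one branched neighbour while the C6 hydroxyl is flanked by two branched carbons; the non-basic conditions keep the γ-hydroxy allyl ester from lactonising.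

**Step 13**
Reactants: 25
Product: 26 15-hydroxy derivative (5S,6S,7S,8R,10R,3'R) of ester 25
Conditions: SeO2 (0.5 equiv), t-BuOOH, CH2Cl2, 25 °C
Reagents that add atoms: tert-butyl hydroperoxide (CC(C)(C)OO)
Why: SeO2 allylic hydroxylation (ene reaction then 2,3-sigmatropic shift) at the only allylic methyl of an electron-rich alkene, the isopropenyl CH3; the C5 descriptor changes only through ligand priority.

**Step 14**
Reactants: 26
Product: 28 target CNP0348657.1 (5S,6S,7S,8R,10R,3'R), via silylated acid 27 (not isolated)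
Conditions: Pd(PPh3)4 (5 mol %), morpholine, THF, 0 °C; then TBAF–AcOH (1:1), THF, 25 °C; work-up at pH 5
Reagents that add atoms: none
Why: Palladium-catalysed allyl transfer to morpholine (Tsuji–Trost deallylation) frees the acid as its carboxylate, which cannot lactonise, and buffered fluoride then removes both silyl ethers without touching a stereocentre.

**Compound list**
1 | (1S,5S)-(−)-verbenone | CC1=CC(=O)[C@H]2C[C@@H]1C2(C)C | starting material
2 | vinylmagnesium bromide | C=C[Mg]Br | starting material
3 | bromomagnesium enolate of 4 | C[C@]1(C=C)C=C(O[Mg]Br)[C@H]2C[C@@H]1C2(C)C | intermediate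
4 | (1S,4R,5R)-4,6,6-trimethyl-4-vinylbicyclo[3.1.1]heptan-2-one | C[C@]1(C=C)CC(=O)[C@H]2C[C@@H]1C2(C)C | intermediate
5 | (4R,5R)-5-methyl-4-(prop-1-en-2-yl)-5-vinylcyclohex-1-en-1-yl acetate | C=C[C@@]1(C)CC(OC(C)=O)=CC[C@@H]1C(C)=C | intermediate
6 | (3R,4R)-3-methyl-4-(prop-1-en-2-yl)-3-vinylcyclohexan-1-one | C=C[C@@]1(C)CC(=O)CC[C@@H]1C(C)=C | intermediate
7 | (4R,5R)-5-methyl-4-(prop-1-en-2-yl)-5-vinylcyclohex-2-en-1-one | C=C[C@@]1(C)CC(=O)C=C[C@@H]1C(C)=C | intermediate
8 | (1S,4R,5R,6S)-4-methyl-5-(prop-1-en-2-yl)-4-vinyl-7-oxabicyclo[4.1.0]heptan-2-one | C=C[C@@]1(C)CC(=O)[C@H]2O[C@H]2[C@@H]1C(C)=C | intermediate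
9 | (1R,5R,6R)-5-methyl-6-(prop-1-en-2-yl)-5-vinylcyclohex-2-en-1-ol | C=C[C@@]1(C)CC=C[C@@H](O)[C@@H]1C(C)=C | intermediate
10 | Meldrum's acid (2,2-dimethyl-1,3-dioxane-4,6-dione) | CC1(C)OC(=O)CC(=O)O1 | starting material
11 | 3-oxo-3-{[(1R,5R,6R)-5-methyl-6-(prop-1-en-2-yl)-5-vinylcyclohex-2-en-1-yl]oxy}propanoic acid | C=C[C@@]1(C)CC=C[C@@H](OC(=O)CC(=O)O)[C@@H]1C(C)=C | intermediate
12 | 2-bromo derivative of 11 (both C2 epimers) | C=C[C@@]1(C)CC=C[C@@H](OC(=O)C(Br)C(=O)O)[C@@H]1C(C)=C | intermediate
13 | bromo lactone acid (5R,6S,7S,8S,10R): γ-lactone O6–CO–C11–C7, CO2H on C11, Br on C8 trans to C11 | C=C[C@@]1(C)C[C@H](Br)[C@H]2C(C(=O)O)C(=O)O[C@H]2[C@@H]1C(C)=C | intermediate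
14 | bis-γ-lactone (5R,6S,7R,8R,10R,11S): C11 on C7 carries two lactone carbonyls closed onto O6 and O8, all cis | C=C[C@@]1(C)C[C@H]2OC(=O)[C@H]3C(=O)O[C@@H]([C@@H]1C(C)=C)[C@@H]23 | intermediate
15 | formaldehyde | C=O | starting material
16 | dilithium [(1R,2S,3R,4R,6R)-2,6-dihydroxy-4-methyl-3-(prop-1-en-2-yl)-4-vinylcyclohexyl]malonate | C=C[C@@]1(C)C[C@@H](O)[C@@H](C(C(=O)[O-])C(=O)[O-])[C@@H](O)[C@@H]1C(C)=C.[Li+].[Li+] | intermediate
17 | lithium 2-[(1R,2S,3R,4R,6R)-2,6-dihydroxy-4-methyl-3-(prop-1-en-2-yl)-4-vinylcyclohexyl]acrylate | C=C[C@@]1(C)C[C@@H](O)[C@@H](C(=C)C(=O)[O-])[C@@H](O)[C@@H]1C(C)=C.[Li+] | intermediate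
18 | allyl 2-[(1R,2S,3R,4R,6R)-2,6-dihydroxy-4-methyl-3-(prop-1-en-2-yl)-4-vinylcyclohexyl]acrylate | C=C[C@@]1(C)C[C@@H](O)[C@@H](C(=C)C(=O)OCC=C)[C@@H](O)[C@@H]1C(C)=C | intermediate
19 | (tert-butyldimethylsilyloxy)acetaldehyde | O=CCO[Si](C)(C)C(C)(C)C | starting material
20 | 1,1,1,3,3,3-hexafluoropropan-2-yl acrylate | C=CC(=O)OC(C(F)(F)F)C(F)(F)F | starting material
21 | 1,1,1,3,3,3-hexafluoropropan-2-yl (3R)-4-[(tert-butyldimethylsilyl)oxy]-3-hydroxy-2-methylidenebutanoate | C=C(C(=O)OC(C(F)(F)F)C(F)(F)F)[C@@H](O)CO[Si](C)(C)C(C)(C)C | intermediate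
22 | 1,1,1,3,3,3-hexafluoropropan-2-yl (3R)-3,4-bis[(tert-butyldimethylsilyl)oxy]-2-methylidenebutanoate | C=C(C(=O)OC(C(F)(F)F)C(F)(F)F)[C@@H](O[Si](C)(C)C(C)(C)C)CO[Si](C)(C)C(C)(C)C | intermediate
23 | (3R)-3,4-bis[(tert-butyldimethylsilyl)oxy]-2-methylidenebutanoic acid | C=C(C(=O)O)[C@@H](O[Si](C)(C)C(C)(C)C)CO[Si](C)(C)C(C)(C)C | intermediate
24 | mixed anhydride of 23 and 2,4,6-trichlorobenzoic acid | C=C(C(=O)OC(=O)c1c(Cl)cc(Cl)cc1Cl)[C@@H](O[Si](C)(C)C(C)(C)C)CO[Si](C)(C)C(C)(C)C | intermediate
25 | O8 ester (5R,6S,7S,8R,10R,3'R): diol 18 acylated at O8 by acid 23 | C=C[C@@]1(C)C[C@@H](OC(=O)C(=C)[C@@H](O[Si](C)(C)C(C)(C)C)CO[Si](C)(C)C(C)(C)C)[C@@H](C(=C)C(=O)OCC=C)[C@@H](O)[C@@H]1C(C)=C | intermediate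
26 | 15-hydroxy derivative (5S,6S,7S,8R,10R,3'R) of 25 | C=C[C@@]1(C)C[C@@H](OC(=O)C(=C)[C@@H](O[Si](C)(C)C(C)(C)C)CO[Si](C)(C)C(C)(C)C)[C@@H](C(=C)C(=O)OCC=C)[C@@H](O)[C@@H]1C(=C)CO | intermediate
27 | C12 carboxylic acid of 26 (bis-silyl ether) | C=C[C@@]1(C)C[C@@H](OC(=O)C(=C)[C@@H](O[Si](C)(C)C(C)(C)C)CO[Si](C)(C)C(C)(C)C)[C@@H](C(=C)C(=O)O)[C@@H](O)[C@@H]1C(=C)CO | intermediate
28 | (5S,6S,7S,8R,10R)-8-{[(3R)-3,4-dihydroxy-2-methylidenebutanoyl]oxy}-6,15-dihydroxyelema-1,3,11(13)-trien-12-oic acid (CNP0348657.1) | C=C[C@@]1(C)C[C@@H](OC(=O)C(=C)[C@@H](O)CO)[C@@H](C(=C)C(=O)O)[C@@H](O)[C@@H]1C(=C)CO | target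

**Step count**
Total: 14 steps. Longest linear sequence: 11 steps (steps 1–8, then 12–14); the side-chain acid takes 3 steps (9–11).

**Steps most likely to fail**

Step 7, the proposed tandem, is the least certain: the bromomalonate may decarboxylate, the ester-tethered radical closure may be slow, or the bromide may be lost by elimination. The fallback uses known nitrone chemistry, sets out from 9 and comes back at 18. Alcohol 9 is esterified with pyruvic acid (DCC, DMAP) to the pyruvate ester F1. Condensation with N-methylhydroxylamine and heating in toluene lets the tethered ketonitrone add across C7=C8 (intramolecular nitrone cycloaddition), giving the isoxazolidine lactone F2 with C6–O, C7–C11 and C8–O all cis. N-Methylation (MeOTf) and reductive N–O cleavage (Zn, AcOH) give the dimethylamino lactone F3. N-Oxidation (mCPBA, −20 °C) and Cope elimination, which can only run towards the methyl group because the C7 hydrogen is anti to nitrogen, give the methylene lactone F4. LiOH, then allyl bromide in DMF, opens the lactone and gives 18.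

Step 8 packs three operations into one flask; partial relactonisation before the methylenation or during alkylation would give lactone mixtures. The fallback sets out from 14 and comes back at 17. A Mannich reaction of the acidic C11–H with Eschenmoser's salt (Et3N, CH2Cl2) gives the Mannich base F5, and MeI gives the ammonium iodide F6. LiOH then opens both lactones, and the β-ammonio malonate loses CO2 and trimethylamine at 25 °C to give 17, which is allylated as before to 18.

Step 12 depends on the C8 hydroxyl out-competing the C6 hydroxyl and on the γ-hydroxy ester not lactonising under DMAP. The fallback sets out from 18 and 23 and comes back at 25. Diol 18 is heated with Bu2SnO (toluene, water removal) to the stannylene acetal F7, which activates the less hindered equatorial O8. Acid 23 is converted with 1-chloro-N,N,2-trimethylpropenylamine into the acid chloride F8, which acylates F7 at O8 at 0 °C without added base to give 25.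

**Further compounds**
F1 | step 7 | pyruvate ester of 9 | C=C[C@@]1(C)CC=C[C@@H](OC(=O)C(C)=O)[C@@H]1C(C)=C
F2 | step 7 | isoxazolidine lactone (N-methyl, C11-methyl, O6 lactone, O8 in the isoxazolidine) | C=C[C@@]1(C)C[C@H]2ON(C)[C@@]3(C)C(=O)O[C@@H]([C@@H]1C(C)=C)[C@@H]23
F3 | step 7 | dimethylamino lactone with free C8 hydroxyl | C=C[C@@]1(C)C[C@@H](O)[C@@H]2[C@@H](OC(=O)[C@]2(C)N(C)C)[C@@H]1C(C)=C
F4 | step 7 | methylene lactone (O6 lactone) with free C8 hydroxyl | C=C[C@@]1(C)C[C@@H](O)[C@H]2C(=C)C(=O)O[C@H]2[C@@H]1C(C)=C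
F5 | step 8 | Mannich base of 14 (dimethylaminomethyl on C11) | C=C[C@@]1(C)C[C@H]2OC(=O)[C@@]3(CN(C)C)C(=O)O[C@@H]([C@@H]1C(C)=C)[C@@H]23
F6 | step 8 | trimethylammonium iodide of F5 | C=C[C@@]1(C)C[C@H]2OC(=O)[C@@]3(C[N+](C)(C)C)C(=O)O[C@@H]([C@@H]1C(C)=C)[C@@H]23.[I-]
F7 | step 12 | dibutylstannylene acetal of 18 | C=C[C@@]1(C)C[C@H]2O[Sn](CCCC)(CCCC)O[C@@H]([C@@H]1C(C)=C)[C@@H]2C(=C)C(=O)OCC=C
F8 | step 12 | acid chloride of 23 | C=C(C(=O)Cl)[C@@H](O[Si](C)(C)C(C)(C)C)CO[Si](C)(C)C(C)(C)C
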